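(The readings come from a simulation on assumed constants, noise included.)

The pitfall in this flask was to call the nucleophile the limiting reagent and expect the electrophile to stop at one nucleophile each.

| setting | Wednesday's | Monday's | flask |
|---|---|---|---|
| electrophile | 14 mM | 22 mM | 10 mM |
| nucleophile | 9 mM | 9 mM | 9.00 mM |
| solid base | 5 mM | 5 mM | 5.00 mM |
| remark | run made earlier | run made earlier |  |
| time |  |  | 15 min |

- Wednesday's (time / min: electrophile / %, target / %): 2.00: 57.1, 25.5; 4.00: 44.1, 24.7; 5.00: 40.6, 22.6; 8.00: 30.9, 19.2; 10.0: 26.0, 16.5
- Monday's (time / min: electrophile / %, target / %): 2.00: 63.8, 14.7; 4.00: 54.4, 9.0; 5.00: 49.9, 9.8; 8.00: 44.3, 8.2; 10.0: 41.4, 5.8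

(each reading ± 1 percentage point)

- given per volume of solution although it is solid: solid base
- what was read earlier has a scatter of 1 percentage point, one standard deviation
- at the start none of the solid base is in solution
- the earlier runs do not show how much of nucleophile is bound; that part of a forecast is a guess

1. part of the electrophile that has reacted at 15 min
2. share of the unused nucleophile that is free and not bound as protonated nucleophile, at 15 min

I tried that rule on Monday's run. It allowed 40.9% of the electrophile, yet 58.6% had reacted by 10.0 min, more than the rule allowed. In Wednesday's run the target fell from 25.5% to 16.5% while the electrophile kept falling, so I took it that target takes up a second electrophile. Each nucleophile that reacts also releases acid, and as a bench assumption, not a finding, I let that acid sit on solid base or on a second nucleophile. Freezing these two counts, I called 14.0 mM, the nucleophile plus solid base of this flask, its electrophile ceiling: the electrophile a charge can pay for on that assumption. Monday's ceiling was 63.6% of its charge, above the reading. For this flask the ratio is 140%, so the ceiling is larger than the charge and sets no stop. Here the rule ends and rate takes over. I committed to no figure beyond more than the 74.0% read on Wednesday at 10.0 min.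

The forecast was 91% reacted and 40% of the unused nucleophile free, with the grounds that “base is used up within roughly 10–15 min”.

    solid base ⇌ free base, rate k1*(cs1 - [free base]) while solid is left; crystals form when [free base] > cs1 (solubility = 1.50 mM, k = 0.0732 min⁻¹)
    electrophile + nucleophile → acid set free + target (k = 120 M⁻¹ min⁻¹)
    acid set free + free base ⇌ salt of the base (K = 65700 M⁻¹, k = 36.5 M⁻¹ min⁻¹)
    nucleophile + acid set free ⇌ protonated nucleophile, settled at all times (K = 5700 M⁻¹)
    acid set free → by-product carried off (k = 0.0778 min⁻¹)
    electrophile + target → side product (k = 21.2 M⁻¹ min⁻¹)

The flask gave 89.6% reacted, close to the forecast, and 11.2% free, 29 percentage points below it. At 15.0 min, 77.6% of the solid base was still solid, and 2.66 mM of protonated nucleophile stood beside free nucleophile at 3.73% of its charge. The electrophile used, 8.96 mM, was 64.0% of the ceiling.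

With 25 mM of electrophile, the ceiling allows 56.0% of the charge. That neighbouring flask reacted 60.2%, 4.2 points past it, so the ceiling was an estimate there and not a bound, and 3.33 mM of by-product carried off stood in that flask at 15.0 min.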